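Target is what dawn and midnight are asked for at 6.0 min, and the earlier runs show how it accumulates.

| flask | substrate | partner | remark | time |
|---|---|---|---|---|
| amber | 0.045 M | 0.22 M | run made earlier |  |
| violet | 0.095 M | 0.22 M | run made earlier |  |
| teal | 0.14 M | 0.22 M | run made earlier |  |
| green | 0.20 M | 0.088 M | run made earlier |  |
| dawn | 0.20 M | 0.220 M |  | 6.0 min |
| midnight | 0.050 M | 0.0600 M |  | 6.0 min |

| run | time / min | target / % | substrate / % |
|---|---|---|---|
| amber | 0.500 | 5.8 | 92.2 |
| amber | 1.50 | 15.3 | 83.5 |
| amber | 3.00 | 23.6 | 77.4 |
| amber | 4.00 | 27.1 | 70.7 |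
| amber | 6.00 | 33.3 | 63.8 |
| violet | 0.500 | 4.4 | 94.3 |
| violet | 0.833 | 6.8 | 89.5 |
| violet | 1.50 | 10.1 | 87.2 |
| violet | 3.00 | 17.1 | 80.0 |
| violet | 6.00 | 28.5 | 70.2 |
| teal | 0.500 | 5.1 | 93.8 |
| teal | 1.50 | 9.9 | 87.5 |
| teal | 3.00 | 18.0 | 84.0 |
| teal | 4.00 | 19.4 | 80.3 |
| teal | 6.00 | 22.7 | 75.2 |
| green | 0.500 | 1.6 | 94.7 |
| green | 1.50 | 4.8 | 91.6 |
| green | 3.00 | 6.9 | 89.8 |
| green | 4.00 | 8.6 | 87.0 |
| green | 6.00 | 11.1 | 84.7 |

(readings scatter by 1 percentage point)



* the flask that ends with the higher amount of target, in percent of the substrate charged, or "neither" when 2 percentage points or less lies between them (dawn / midnight / neither)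
* final target, as a percentage of the substrate charged, in dawn
* final target, as a percentage of the substrate charged, in midnight

In the first instants, the amber, violet and teal runs, which share 0.22 M of partner, read 5.8 %, 4.4 % and 5.1 % target at 0.500 min, although their substrate charges run from 0.045 M to 0.14 M. Within a scatter of 1 percentage point, I read that as an opening pseudo-first-order in substrate. Later they part: by 6.00 min they read 33.3 %, 28.5 % and 22.7 %. Teal holds 0.0318 M of target and amber 0.0150 M, so I suspect a brake that grows with molar c(target). Between 1.50 min and 6.00 min, time grows by a factor of 4.00, while target grows by 2.29 in teal and 2.31 in green, readings not far above the square root of that factor, 2.00.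

Toward the end, teal still holds 75.2 % of its substrate, so I treat both concentrations as roughly constant and take the rate as proportional to c(substrate) c(partner)/c(target). Integrated, this makes the squared fraction of target at a fixed time follow the equivalents, c(partner)/c(substrate). Teal gives 0.0328 and green 0.0280. Their geometric mean is my brake number 0.0303, the squared fraction of target at that time per equivalent of partner. Dawn has 1.10 equivalents and midnight 1.20, so I reckon 18.3 % for dawn and 19.1 % for midnight. They lie 0.80 points apart, less than the margin of 2 points, so my answer is neither.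

The forecast also reads “product inhibition”, but differs from my reckoning: dawn 20.5 % (range 17 % to 26 %), midnight 11.5 % (range 7.5 % to 14.5 %), and more target in dawn.

The flasks end at 19.8 % in dawn and 19.3 % in midnight: neither.

    substrate ⇌ intermediate + leaving ligand (K = 2.10 × 10⁻⁴ M, k = 0.180 min⁻¹)
    partner + intermediate → target (k = 27.0 M⁻¹ min⁻¹)
    substrate + intermediate → side product (k = 1.20 M⁻¹ min⁻¹)

Read back from these results, the brake number is 0.0357 in dawn and 0.0311 in midnight. The neighbour of midnight, charged with 0.036 M of partner, has 0.720 equiv. My brake number 0.0303 gives it 14.8 % target, and that flask ends at 14.4 % target, with 82 % of its substrate and 80 % of its partner left.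

(The numbers in the tables were computed on assumed constants; noise was put on by code.)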